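(The data stem from a simulated flask with constants of no real substance; the scatter is artificial.)

Count turnovers.

| flask | starting complex | incoming ligand | remark | time |
|---|---|---|---|---|
| gamma | 0.40 M | 1 equiv | run made earlier |  |
| eta | 0.40 M | 4.7 equiv | run made earlier |  |
| dawn | 0.40 M | 3.00 equiv |  | 20 min |
| dusk | 0.40 M | 0.800 equiv |  | 20 min |

| run | time / min | complex with two exchanged / % | complex with one exchanged / % |
|---|---|---|---|
| gamma | 2.00 | 1 | 7 |
| gamma | 4.00 | 0 | 8 |
| gamma | 6.00 | 1 | 13 |
| gamma | 8.00 | 2 | 12 |
| gamma | 10.0 | 0 | 15 |
| gamma | 12.0 | 0 | 17 |
| gamma | 15.0 | 2 | 17 |
| eta | 2.00 | 2 | 17 |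
| eta | 4.00 | 2 | 30 |
| eta | 6.00 | 0 | 40 |
| eta | 8.00 | 5 | 47 |
| eta | 10.0 | 4 | 50 |
| eta | 12.0 | 5 | 50 |
| eta | 15.0 | 6 | 55 |

(scatter of a reading: 1.5 percentage points)

* which of these holds the largest part of the starting complex at the end of dawn (complex with two exchanged / starting complex / complex with one exchanged)
* which of these holds the largest part of the starting complex at the end of dusk (complex with two exchanged / starting complex / complex with one exchanged)
* complex with two exchanged at the end of dawn, in percent of the starting complex charged



You have two flasks to call, dawn and dusk, and the runs gamma and eta show the pace of exchange. The first eta reading has 19.0% exchanged, one and two together, after 2.00 min with 4.7 equiv. Take that pace as pseudo-first-order, scaling with equivalents and with time. The turnover count, how many times over the exchange would replace the charge, is that share times the ratio of equivalents times the ratio of times: for dawn 1.21, for dusk 0.323. In this reckoning, which counts exchange as the one way out of starting complex, what stays unexchanged goes as exp(−count), so its two sides stand equal at 0.693. Dawn lies above that and dusk below it, so I call complex with one exchanged for dawn and starting complex for dusk.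

Was one number enough? Eta at 15.0 min has a count of 1.43, which gives 75.9% exchanged, but the reading is less, 61.0%. Scaling dawn's 70.3% by that shortfall gives 56.4% exchanged. For two exchanged at dawn, eta's 5% at 12.0 min scaled by equivalents gives 3.19%. In this reckoning that leaves more complex with one exchanged than starting complex, so my call stands.

The forecast differs at dawn: it names starting complex there and starting complex at dusk, with 4% two exchanged at dawn, between 2% and 7%, adding “Ignoring reversibility would favour the one-exchanged complex”.

Dawn gives complex with one exchanged, 47.4% against 12.9% starting complex, with 3.92% two exchanged; dusk gives starting complex, 27.0%.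

    2 starting complex → self-condensation product (k = 0.120 L mol⁻¹ min⁻¹)
    complex with one exchanged + incoming ligand ⇌ leaving ligand + complex with two exchanged (K = 0.140, k = 0.00610 L mol⁻¹ min⁻¹)
    starting complex + incoming ligand ⇌ leaving ligand + complex with one exchanged (K = 35.0, k = 0.0640 L mol⁻¹ min⁻¹)

At dawn the count of 1.21 gave 29.8% unexchanged, but the flask holds 12.9% starting complex and 35.8% self-condensation product, each unit of it counting as two. On the neighbouring flask, dawn with 5.10 equiv, the count is 2.06, above 0.693, and complex with one exchanged stands at 59.2% against 5.8% starting complex.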